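**Strategy.** The cyclopentane ring (C1–C5, daucane numbering) is cut at C3–C4 and C1–C2. C2–C3 is an acrylic two-carbon unit: its β-carbon C3 meets the carbonyl carbon C4, two electrophilic carbons joined through a samarium ketyl, and its α-carbon C2 then adds as an enolate to C1 of an enoate. One SmI2 operation on an acyclic keto enoate thus builds the ring, the tertiary carbinol C4, quaternary C1 and a C2 acyl handle later converted into the acetate by Baeyer–Villiger oxidation. The step exploits the 1,3-dioxygenated C2–C3–C4 triad beside quaternary C1. Ring-closing metathesis (C8=C9) then forms the seven-membered ring; directed epoxidation and acylation finish.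

Key step: step 5

Remark: daucane numbering is used for the bicyclic compounds and, when stereocontrol is discussed, for the matching atoms of their precursors: C1 (quaternary ring-fusion carbon with CH3), C2 (CH–OAc), C3 (CH2), C4 (C(OH)i-Pr), C5 (ring-fusion CH), C6 (CH–O-veratroyl), C7 (CH2), C8 (C–CH3), C9 (CH), C10 (CH2).
Assumption: the sense of induction of Ipc2BOTf in step 3 is taken by analogy with ethyl ketone aldols; the antipodal borane would be used if the opposite sense is found.

Step 1
Reactants: 1 3-methylbutan-2-one; 2 methyl but-2-ynoate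
Product: 3 methyl (2E)-3,6-dimethyl-5-oxohept-2-enoate
Conditions: LDA (LiN(i-Pr)2), THF, −78 °C; 2, −78 → −30 °C; AcOH
Reagents that add atoms: none
Why: The kinetic lithium enolate (CH3 side) adds in Michael fashion to the ynoate, and in-flask proton transfer to the doubly activated CH2 followed by protonation should give mainly the more stable (E)-enoate (conjugate addition of a ketone enolate to an alkynoate); no stereocenter is formed.

Step 2
Reactants: 4 3-methylbut-3-en-1-ol
Product: 5 3-methylbut-3-enal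
Conditions: Dess–Martin periodinane, CH2Cl2, 0 °C; used at once as a solution
Reagents that add atoms: none
Why: Dess–Martin oxidation of the primary alcohol under neutral conditions stops at the β,γ-unsaturated aldehyde, which is used at once to avoid isomerisation to the conjugated enal.

Step 3
Reactants: 3 methyl (2E)-3,6-dimethyl-5-oxohept-2-enoate; 5 3-methylbut-3-enal
Product: 6 methyl (2E,4R,5S)-5-hydroxy-3,7-dimethyl-4-(2-methylpropanoyl)octa-2,7-dienoate
Conditions: (+)-Ipc2BOTf, i-Pr2NEt, CH2Cl2, −78 °C; 5, −78 → −20 °C; H2O2, pH 7 buffer, MeOH, 0 °C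
Reagents that add atoms: none
Why: Paterson boron aldol reaction: enolisation at the activated CH2 gives the (Z)-boron enolate, which adds to 5 through a chair Zimmerman–Traxler transition state to give the syn aldol (C4/C5 of 6, the later C5/C6), the isopinocampheyl ligands choosing the enolate face and hence the absolute configuration.

Step 4
Reactants: 6 methyl (2E,4R,5S)-5-hydroxy-3,7-dimethyl-4-(2-methylpropanoyl)octa-2,7-dienoate
Product: 7 methyl (2E,4R,5S)-5-[(tert-butyldimethylsilyl)oxy]-3,7-dimethyl-4-(2-methylpropanoyl)octa-2,7-dienoate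
Conditions: TBSOTf, 2,6-lutidine, CH2Cl2, −78 °C
Reagents that add atoms: tert-butyldimethylsilyl triflate, CC(C)(C)[Si](C)(C)OS(=O)(=O)C(F)(F)F
Why: Silylation of the secondary alcohol at −78 °C with a hindered base should not epimerise the acidic C4–H, and it removes the hydroxyl that would allow retro-aldol cleavage or samarium chelation in the next step.

Step 5
Reactants: 7 methyl (2E,4R,5S)-5-[(tert-butyldimethylsilyl)oxy]-3,7-dimethyl-4-(2-methylpropanoyl)octa-2,7-dienoate; 8 N,N-dimethylprop-2-enamide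
Product: 10 methyl 2-[(1S,2S,4S,5R)-5-[(1S)-1-[(tert-butyldimethylsilyl)oxy]-3-methylbut-3-en-1-yl]-2-(dimethylcarbamoyl)-4-hydroxy-1-methyl-4-(propan-2-yl)cyclopentyl]acetate, via samarium alkoxide–amide enolate 9 (not isolated)
Conditions: SmI2 (3 equiv), THF, −78 → 0 °C, no proton source; sat. aq. NH4Cl
Reagents that add atoms: none
Why: SmI2 reduces the isopropyl ketone of 7 to a samarium ketyl whose carbon (C4) adds to the CH2 terminus (C3) of acrylamide 8, a second SmI2 reduces the α-carbamoyl radical to the samarium amide enolate 9, and the enolate carbon (C2) then adds to the enoate β-carbon (C1) before any proton source is present. The closest known reaction type is the SmI2 ketone–acrylate (acrylamide) reductive coupling, a ketyl–olefin union of two electrophilic carbons, run as a sequenced radical–anionic reaction in which the samarium enolate is trapped by a carbon electrophile. The cyclopentane is closed by a 5-exo-trig Michael addition. C4 is set by Felkin–Anh-type addition anti to the silyloxy-bearing carbon of the side chain; C2 by the trivalent samarium bridge between the C4 alkoxide and the enolate oxygen, which places the carbamoyl group cis to the C4 oxygen; C1 by the ring closure, which puts the larger CH2CO2Me arm trans to both neighbouring substituents (side chain on C5, amide on C2) and the methyl cis. The step needs the ketone to be reduced in preference to the enoate and the enolate to cyclise faster than it is protonated; the β,β-disubstituted enoate is not reduced by SmI2 without HMPA, the silyl ether blocks chelation and retro-aldol, and the absence of a proton donor keeps the enolate alive.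

Step 6
Reactants: 10 methyl 2-[(1S,2S,4S,5R)-5-[(1S)-1-[(tert-butyldimethylsilyl)oxy]-3-methylbut-3-en-1-yl]-2-(dimethylcarbamoyl)-4-hydroxy-1-methyl-4-(propan-2-yl)cyclopentyl]acetate
Product: 11 (1S,2S,3R,4S)-3-[(1S)-1-[(tert-butyldimethylsilyl)oxy]-3-methylbut-3-en-1-yl]-4-hydroxy-N,N,2-trimethyl-2-(2-oxoethyl)-4-(propan-2-yl)cyclopentane-1-carboxamide
Conditions: i-Bu2AlH (2.2 equiv), CH2Cl2, −78 °C; aq. Rochelle salt
Reagents that add atoms: none
Why: At −78 °C i-Bu2AlH should reduce the unhindered methyl ester to the aldehyde through a stable aluminium hemiacetal, while the hindered tertiary amide next to the quaternary centre is left (chemoselective partial reduction of an ester).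

Step 7
Reactants: 11 (1S,2S,3R,4S)-3-[(1S)-1-[(tert-butyldimethylsilyl)oxy]-3-methylbut-3-en-1-yl]-4-hydroxy-N,N,2-trimethyl-2-(2-oxoethyl)-4-(propan-2-yl)cyclopentane-1-carboxamide
Product: 12 (1S,2S,3R,4S)-3-[(1S)-1-[(tert-butyldimethylsilyl)oxy]-3-methylbut-3-en-1-yl]-4-hydroxy-N,N,2-trimethyl-4-(propan-2-yl)-2-(prop-2-en-1-yl)cyclopentane-1-carboxamide
Conditions: Ph3PCH3Br, KN(SiMe3)2, THF, 0 °C
Reagents that add atoms: methyltriphenylphosphonium bromide, C[P+](c1ccccc1)(c1ccccc1)c1ccccc1.[Br-]
Why: Wittig methylenation of the aldehyde gives the allyl group on C1; the non-stabilised ylide should not touch the amide or the silyl ether.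

Step 8
Reactants: 12 (1S,2S,3R,4S)-3-[(1S)-1-[(tert-butyldimethylsilyl)oxy]-3-methylbut-3-en-1-yl]-4-hydroxy-N,N,2-trimethyl-4-(propan-2-yl)-2-(prop-2-en-1-yl)cyclopentane-1-carboxamide
Product: 13 (1S,2S,4S,5R,6S)-6-[(tert-butyldimethylsilyl)oxy]-4-hydroxy-N,N-dimethyldauc-8-ene-2-carboxamide
Conditions: second-generation Grubbs catalyst RuCl2(=CHPh)(H2IMes)(PCy3) (5 mol%), CH2Cl2, 40 °C
Reagents that add atoms: none
Why: Ring-closing metathesis between the allyl group on C1 and the 2-methylallyl group of the C5 side chain forms the trisubstituted C8=C9 alkene and the seven-membered ring with loss of ethene; the trans arrangement of the two arms on the cyclopentane, fixed in step 5, becomes the trans ring fusion.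

Step 9
Reactants: 13 (1S,2S,4S,5R,6S)-6-[(tert-butyldimethylsilyl)oxy]-4-hydroxy-N,N-dimethyldauc-8-ene-2-carboxamide
Product: 14 1-[(1S,2S,4S,5R,6S)-6-[(tert-butyldimethylsilyl)oxy]-4-hydroxydauc-8-en-2-yl]ethan-1-one
Conditions: MeLi (3 equiv), THF, −78 → 0 °C; H2O
Reagents that add atoms: methyllithium, [Li]C
Why: Methyllithium adds to the N,N-dimethylamide to give a tetrahedral lithium hemiaminal that does not collapse before work-up, so the methyl ketone should form without over-addition (amide-to-ketone acyl substitution); C2 keeps its thermodynamically preferred configuration cis to the C4 hydroxyl.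

Step 10
Reactants: 14 1-[(1S,2S,4S,5R,6S)-6-[(tert-butyldimethylsilyl)oxy]-4-hydroxydauc-8-en-2-yl]ethan-1-one
Product: 15 1-[(1S,2S,4S,5R,6S)-4,6-dihydroxydauc-8-en-2-yl]ethan-1-one
Conditions: HF·pyridine, THF, 0 °C → rt
Reagents that add atoms: none
Why: Fluoride cleaves the Si–O bond of the secondary silyl ether and frees the C6 hydroxyl needed to direct the epoxidation.

Step 11
Reactants: 15 1-[(1S,2S,4S,5R,6S)-4,6-dihydroxydauc-8-en-2-yl]ethan-1-one
Product: 16 1-[(1S,2S,4S,5R,6S,8R,9S)-8,9-epoxy-4,6-dihydroxydaucan-2-yl]ethan-1-one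
Conditions: VO(acac)2 (5 mol%), t-BuOOH, CH2Cl2, 0 °C
Reagents that add atoms: tert-butyl hydroperoxide, CC(C)(C)OO
Why: Vanadium-catalysed hydroxyl-directed epoxidation: the vanadate ester of the homoallylic C6 alcohol delivers the peroxide oxygen to the alkene face syn to that hydroxyl, which sets C8 and C9.

Step 12
Reactants: 16 1-[(1S,2S,4S,5R,6S,8R,9S)-8,9-epoxy-4,6-dihydroxydaucan-2-yl]ethan-1-one
Product: 17 (1S,2S,4S,5R,6S,8R,9S)-8,9-epoxy-4,6-dihydroxydaucan-2-yl acetate
Conditions: mCPBA, NaHCO3, CH2Cl2, rt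
Reagents that add atoms: 3-chloroperbenzoic acid, OOC(=O)c1cccc(Cl)c1
Why: Baeyer–Villiger oxidation: in the Criegee adduct the secondary C2 migrates in preference to methyl with retention of configuration, turning the acetyl group into the C2 acetate; no alkene is left to compete and hydrogen carbonate buffering protects the epoxide.

Step 13
Reactants: 17 (1S,2S,4S,5R,6S,8R,9S)-8,9-epoxy-4,6-dihydroxydaucan-2-yl acetate; 18 3,4-dimethoxybenzoyl chloride
Product: 19 (1S,2S,4S,5R,6S,8R,9S)-2-acetoxy-8,9-epoxy-4-hydroxydaucan-6-yl 3,4-dimethoxybenzoate (CNP0330776.1)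
Conditions: Et3N, DMAP (cat.), CH2Cl2, 0 °C → rt
Reagents that add atoms: none
Why: DMAP-catalysed acylation esterifies the secondary C6 hydroxyl, while the tertiary C4 hydroxyl is too hindered to react.

**Compound list**

1 | 3-methylbutan-2-one | CC(C)C(C)=O | starting material
2 | methyl but-2-ynoate | CC#CC(=O)OC | starting material
3 | methyl (2E)-3,6-dimethyl-5-oxohept-2-enoate | CC(C)C(=O)C/C(C)=C/C(=O)OC | intermediate
4 | 3-methylbut-3-en-1-ol | CC(=C)CCO | starting material
5 | 3-methylbut-3-enal | CC(=C)CC=O | intermediate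
6 | methyl (2E,4R,5S)-5-hydroxy-3,7-dimethyl-4-(2-methylpropanoyl)octa-2,7-dienoate | CC(C)C(=O)[C@@H]([C@@H](O)CC(C)=C)/C(C)=C/C(=O)OC | intermediate
7 | methyl (2E,4R,5S)-5-[(tert-butyldimethylsilyl)oxy]-3,7-dimethyl-4-(2-methylpropanoyl)octa-2,7-dienoate | CC(C)C(=O)[C@@H]([C@@H](O[Si](C)(C)C(C)(C)C)CC(C)=C)/C(C)=C/C(=O)OC | intermediate
8 | N,N-dimethylprop-2-enamide | C=CC(=O)N(C)C | starting material
9 | samarium alkoxide–amide enolate from the ketyl–olefin coupling (drawn as the dianion, trivalent samarium counter-ions omitted) | CC(C)[C@@]([O-])(CC=C([O-])N(C)C)[C@@H]([C@@H](O[Si](C)(C)C(C)(C)C)CC(C)=C)/C(C)=C/C(=O)OC | intermediate (not isolated)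
10 | methyl 2-[(1S,2S,4S,5R)-5-[(1S)-1-[(tert-butyldimethylsilyl)oxy]-3-methylbut-3-en-1-yl]-2-(dimethylcarbamoyl)-4-hydroxy-1-methyl-4-(propan-2-yl)cyclopentyl]acetate | CC(C)[C@@]1(O)C[C@H](C(=O)N(C)C)[C@@](C)(CC(=O)OC)[C@@H]1[C@@H](O[Si](C)(C)C(C)(C)C)CC(C)=C | intermediate
11 | (1S,2S,3R,4S)-3-[(1S)-1-[(tert-butyldimethylsilyl)oxy]-3-methylbut-3-en-1-yl]-4-hydroxy-N,N,2-trimethyl-2-(2-oxoethyl)-4-(propan-2-yl)cyclopentane-1-carboxamide | CC(C)[C@@]1(O)C[C@H](C(=O)N(C)C)[C@@](C)(CC=O)[C@@H]1[C@@H](O[Si](C)(C)C(C)(C)C)CC(C)=C | intermediate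
12 | (1S,2S,3R,4S)-3-[(1S)-1-[(tert-butyldimethylsilyl)oxy]-3-methylbut-3-en-1-yl]-4-hydroxy-N,N,2-trimethyl-4-(propan-2-yl)-2-(prop-2-en-1-yl)cyclopentane-1-carboxamide | CC(C)[C@@]1(O)C[C@H](C(=O)N(C)C)[C@@](C)(CC=C)[C@@H]1[C@@H](O[Si](C)(C)C(C)(C)C)CC(C)=C | intermediate
13 | (1S,2S,4S,5R,6S)-6-[(tert-butyldimethylsilyl)oxy]-4-hydroxy-N,N-dimethyldauc-8-ene-2-carboxamide (trans-fused) | CC(C)(C)[Si](C)(C)O[C@H]2CC(C)=CC[C@]3(C)[C@@H](C(=O)N(C)C)C[C@](O)(C(C)C)[C@@H]23 | intermediate
14 | 1-[(1S,2S,4S,5R,6S)-6-[(tert-butyldimethylsilyl)oxy]-4-hydroxydauc-8-en-2-yl]ethan-1-one | CC(C)(C)[Si](C)(C)O[C@H]2CC(C)=CC[C@]3(C)[C@@H](C(C)=O)C[C@](O)(C(C)C)[C@@H]23 | intermediate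
15 | 1-[(1S,2S,4S,5R,6S)-4,6-dihydroxydauc-8-en-2-yl]ethan-1-one | O[C@H]2CC(C)=CC[C@]3(C)[C@@H](C(C)=O)C[C@](O)(C(C)C)[C@@H]23 | intermediate
16 | 1-[(1S,2S,4S,5R,6S,8R,9S)-8,9-epoxy-4,6-dihydroxydaucan-2-yl]ethan-1-one (oxirane oxygen syn to the C6 hydroxyl) | O[C@H]2C[C@@]3(C)O[C@H]3C[C@]3(C)[C@@H](C(C)=O)C[C@](O)(C(C)C)[C@@H]23 | intermediate
17 | (1S,2S,4S,5R,6S,8R,9S)-8,9-epoxy-4,6-dihydroxydaucan-2-yl acetate | O[C@H]2C[C@@]3(C)O[C@H]3C[C@]3(C)[C@@H](OC(C)=O)C[C@](O)(C(C)C)[C@@H]23 | intermediate
18 | 3,4-dimethoxybenzoyl chloride | COc1ccc(C(Cl)=O)cc1OC | starting material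
19 | (1S,2S,4S,5R,6S,8R,9S)-2-acetoxy-8,9-epoxy-4-hydroxydaucan-6-yl 3,4-dimethoxybenzoate (CNP0330776.1) | COc1ccc(C(=O)O[C@H]2C[C@@]3(C)O[C@H]3C[C@]3(C)[C@@H](OC(C)=O)C[C@](O)(C(C)C)[C@@H]23)cc1OC | target

**Step count.** Total: 13 steps. Longest linear sequence: 12 steps (1 → 3 → 6 → 7 → 10 → 11 → 12 → 13 → 14 → 15 → 16 → 17 → 19); step 2 is a one-step branch.

**Steps most likely to fail**

Step 5. The ring closure may not follow the coupling, because the samarium enolate is protonated or attacks the hindered enoate carbon too slowly, and the ketyl may add with poor facial selectivity. The fallback sets out from 7 and comes back at 10, making the two bonds in separate known steps. SmI2/t-BuOH coupling of 7 with methyl acrylate gives the γ-lactone methyl (2E,4R,5S)-5-[(tert-butyldimethylsilyl)oxy]-3,7-dimethyl-4-[(2S)-5-oxo-2-(propan-2-yl)oxolan-2-yl]octa-2,7-dienoate F1. LiN(SiMe3)2 at −78 °C then forms the lactone enolate, which closes the cyclopentane by intramolecular Michael addition to give the bridged lactone methyl 2-[(1S,4S,5S,6R)-6-[(1S)-1-[(tert-butyldimethylsilyl)oxy]-3-methylbut-3-en-1-yl]-5-methyl-3-oxo-1-(propan-2-yl)-2-oxabicyclo[2.2.1]heptan-5-yl]acetate F2; the lactone bridge enforces the cis relation of the C2 carbonyl and the C4 oxygen. Aminolysis of the strained lactone with Me2NH·HCl/AlMe3 gives hydroxy amide 10.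

Step 3. Enantio- and diastereoselectivity may erode in the conjugated boron enolate, the β,γ-unsaturated aldehyde may isomerise, and retro-aldol or epimerisation at the acidic C4 may occur on work-up. The fallback sets out from 3 and 5 and comes back at 6. The lithium enolate of 3 (LDA, −78 °C) and 5 give methyl (2E)-5-hydroxy-3,7-dimethyl-4-(2-methylpropanoyl)octa-2,7-dienoate (mixture of stereoisomers) F3. Dess–Martin oxidation gives the β-diketone methyl (2E)-3,7-dimethyl-4-(2-methylpropanoyl)-5-oxoocta-2,7-dienoate F4, in which C4 is stereolabile. A ketoreductase with NADPH/i-PrOH recycling reduces the less hindered C5 ketone under dynamic kinetic resolution at C4 to give 6.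

Step 12. Migration at the hindered C2 may be slow, and the epoxide may open under the acidic peracid conditions, helped by the neighbouring hydroxyl groups. The fallback sets out from 15 and comes back at 17, with the two oxidations in the reverse order. An alkene-sparing Baeyer–Villiger oxidation of 15 with (Me3SiO)2, SnCl4 and trans-cyclohexane-1,2-diamine gives (1S,2S,4S,5R,6S)-4,6-dihydroxydauc-8-en-2-yl acetate F5. VO(acac)2/t-BuOOH epoxidation directed by the C6 hydroxyl then gives 17.

Further compounds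
F1 | step 5 | methyl (2E,4R,5S)-5-[(tert-butyldimethylsilyl)oxy]-3,7-dimethyl-4-[(2S)-5-oxo-2-(propan-2-yl)oxolan-2-yl]octa-2,7-dienoate | CC(C)[C@@]1(CCC(=O)O1)[C@@H]([C@@H](O[Si](C)(C)C(C)(C)C)CC(C)=C)/C(C)=C/C(=O)OC
F2 | step 5 | methyl 2-[(1S,4S,5S,6R)-6-[(1S)-1-[(tert-butyldimethylsilyl)oxy]-3-methylbut-3-en-1-yl]-5-methyl-3-oxo-1-(propan-2-yl)-2-oxabicyclo[2.2.1]heptan-5-yl]acetate | CC(C)[C@]12C[C@H](C(=O)O1)[C@@](C)(CC(=O)OC)[C@@H]2[C@@H](O[Si](C)(C)C(C)(C)C)CC(C)=C
F3 | step 3 | methyl (2E)-5-hydroxy-3,7-dimethyl-4-(2-methylpropanoyl)octa-2,7-dienoate (mixture of stereoisomers) | CC(C)C(=O)C(C(O)CC(C)=C)/C(C)=C/C(=O)OC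
F4 | step 3 | methyl (2E)-3,7-dimethyl-4-(2-methylpropanoyl)-5-oxoocta-2,7-dienoate | CC(C)C(=O)C(C(=O)CC(C)=C)/C(C)=C/C(=O)OC
F5 | step 12 | (1S,2S,4S,5R,6S)-4,6-dihydroxydauc-8-en-2-yl acetate | O[C@H]2CC(C)=CC[C@]3(C)[C@@H](OC(C)=O)C[C@](O)(C(C)C)[C@@H]23
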